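**Assumption:** the SMILES is read as procyanidin B3 3,3''-di-O-gallate, i.e. (+)-catechin 3-O-gallate-(4α→8)-(+)-catechin 3-O-gallate (upper unit 2R,3S,4S; lower unit 2R,3S); 3,4,5-tris(benzyloxy)benzoic acid is taken as a catalogue compound.

## Retrosynthetic overview

- No ring is built: both chroman systems (rings A and C), both catechol rings B and both galloyl rings are bought; (+)-taxifolin 1 and (+)-catechin 2 supply C2 and C3 of the upper and lower unit.
- Interflavan C4–C8 disconnection: 1 is the precursor of leucocyanidin 3 (C4 electrophile) and 2 is the C8 nucleophile; their union is free procyanidin B3 4 and fixes C4.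
- Key disconnection, the two ester C–O bonds at O3 of each unit: 4 plus two molecules of 3,4,5-tris(benzyloxy)benzoic acid 5 (as imidazolide 6) give bis-ester 7 by a site-selective double O-acylation of the unprotected dimer.
- Last operation: the six benzyl ethers of 7 are removed to give the target 8.

## Route

Step 1
Reactants: 1 (+)-taxifolin [(2R,3R)-dihydroquercetin]; 2 (+)-catechin [(2R,3S)]
Product: 4 procyanidin B3 [(+)-catechin-(4α→8)-(+)-catechin; upper unit 2R,3S,4S; lower unit 2R,3S], via leucocyanidin 3 (not isolated)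
Conditions: NaBH4 (3 equiv), EtOH, N2, rt, 1 h; then 2 (4 equiv), H2O, AcOH to pH 5, rt, 20 h; Sephadex LH-20 (EtOH)
Reagents that add atoms: none
Why: Borohydride ketone reduction gives the flavan-3,4-diol 3, whose C4–OH ionises at pH 5 to a ring-A-stabilised benzylic cation (quinone methide) that alkylates the nucleophilic C8 of 2 in a biomimetic Friedel–Crafts-type proanthocyanidin condensation; attack anti to the C3–OH of the 2,3-trans unit sets C4 as 4α (3,4-trans, 4S), while C2 and C3 of both units come unchanged from 1 and 2, and excess 2 suppresses trimers (the minor 4→6 isomer is removed on the column).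

Step 2
Reactants: 4 procyanidin B3; 5 3,4,5-tris(benzyloxy)benzoic acid
Product: 7 procyanidin B3 3,3''-bis-O-[3,4,5-tris(benzyloxy)benzoate] (all eight phenols free), via acyl imidazolide 6 (not isolated)
Conditions: 5 (2.3 equiv), CDI (2.2 equiv), DMF, rt, 1 h; then 4 (1 equiv), DBU (0.3 equiv), degassed DMF, Ar, 40 °C, 48 h
Reagents that add atoms: none
Why: Proposed new method: an error-correcting (thermodynamically funnelled) O-acylation of a free polyphenol — imidazolide 6 at first acylates phenols and the two C3 alcohols indiscriminately, but every aryl gallate so formed is itself an active ester that imidazole/imidazolide (released from CDI) and phenoxide (from DBU) reopen to 6 or pass on by transesterification, whereas the two secondary alkyl gallates are about 4–5 kcal/mol more stable and are not attacked by these nucleophiles at 40 °C, so the 2.2 equivalents of acyl group drain onto O3 and O3'' with retention (only acyl–O bonds form, no bond at a stereocentre is broken) and the benzyl ethers keep the donor from self-condensing; the closest known reaction types are the DBU-accelerated Staab (CDI) esterification, azole-catalysed alcoholysis of aryl esters and base-promoted phenol-to-alcohol acyl migration, none of which has been used as a self-correcting site-selective acylation of an unprotected oligomeric flavan-3-ol.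

Step 3
Reactants: 7 procyanidin B3 3,3''-bis-O-[3,4,5-tris(benzyloxy)benzoate]
Product: 8 procyanidin B3 3,3''-di-O-gallate (target)
Conditions: H2 (1 atm), Pd(OH)2/C, THF/MeOH/H2O (20:1:1), rt, 16 h; filter under Ar, Sephadex LH-20, freeze-dry
Reagents that add atoms: none
Why: Catalytic hydrogenolysis (O-debenzylation) cleaves only the six aryl benzyl ethers; the gallate esters, the C4–C8 bond, the ring C ether and all five stereocentres are inert under these neutral conditions.

## Compound list

1 | (+)-taxifolin, (2R,3R)-2-(3,4-dihydroxyphenyl)-3,5,7-trihydroxychroman-4-one | O[C@H]1C(=O)c2c(O)cc(O)cc2O[C@@H]1c1ccc(O)c(O)c1 | starting material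
2 | (+)-catechin, (2R,3S)-2-(3,4-dihydroxyphenyl)chroman-3,5,7-triol | O[C@H]1Cc2c(O)cc(O)cc2O[C@@H]1c1ccc(O)c(O)c1 | starting material
3 | leucocyanidin, (2R,3S,4R)-2-(3,4-dihydroxyphenyl)chroman-3,4,5,7-tetrol (2,3-trans-3,4-trans) | O[C@H]1[C@H](O)c2c(O)cc(O)cc2O[C@@H]1c1ccc(O)c(O)c1 | intermediate
4 | procyanidin B3, (+)-catechin-(4α→8)-(+)-catechin (upper 2R,3S,4S; lower 2R,3S) | O[C@H]1[C@H](c2c(O)cc(O)c3c2O[C@H](c2ccc(O)c(O)c2)[C@@H](O)C3)c2c(O)cc(O)cc2O[C@@H]1c1ccc(O)c(O)c1 | intermediate
5 | 3,4,5-tris(benzyloxy)benzoic acid | OC(=O)c1cc(OCc2ccccc2)c(OCc2ccccc2)c(OCc2ccccc2)c1 | starting material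
6 | 1-[3,4,5-tris(benzyloxy)benzoyl]imidazole | O=C(n1ccnc1)c1cc(OCc2ccccc2)c(OCc2ccccc2)c(OCc2ccccc2)c1 | intermediate
7 | procyanidin B3 3,3''-bis-O-[3,4,5-tris(benzyloxy)benzoate] (esters on O3 of both units; upper 2R,3S,4S; lower 2R,3S) | O=C(O[C@H]1[C@H](c2c(O)cc(O)c3c2O[C@H](c2ccc(O)c(O)c2)[C@@H](OC(=O)c2cc(OCc4ccccc4)c(OCc4ccccc4)c(OCc4ccccc4)c2)C3)c2c(O)cc(O)cc2O[C@@H]1c1ccc(O)c(O)c1)c1cc(OCc2ccccc2)c(OCc2ccccc2)c(OCc2ccccc2)c1 | intermediate
8 | procyanidin B3 3,3''-di-O-gallate, (+)-catechin 3-O-gallate-(4α→8)-(+)-catechin 3-O-gallate | O=C(O[C@H]1[C@H](c2c(O)cc(O)c3c2O[C@H](c2ccc(O)c(O)c2)[C@@H](OC(=O)c2cc(O)c(O)c(O)c2)C3)c2c(O)cc(O)cc2O[C@@H]1c1ccc(O)c(O)c1)c1cc(O)c(O)c(O)c1 | target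

## Totals and risks

Total step count: 3. Longest linear sequence: 3 steps (1 → 4 → 7 → 8).

**Step 2 (new error-correcting acylation; highest risk).** The acyl shuffling may be too slow, leaving phenolic gallates; the hindered upper C3–OH may stop at the mono-ester; base may epimerise C2. Inside the step, residual aryl esters can be stripped with NH4OAc in MeOH, which cleaves aryl but not alkyl esters.
Fallback (known chemistry: phenol-selective silylation, Steglich esterification, fluoride desilylation). It sets out from 4 and comes back at 7. Compound 4 is treated with TBSCl and imidazole in DMF, which silylates the eight phenols and leaves the two hindered secondary alcohols free, as is established for monomeric catechins, to give octa-O-(tert-butyldimethylsilyl)procyanidin B3 F1. Both free C3 alcohols are then esterified with 5 (DCC, DMAP, CH2Cl2, rt) to give octa-O-(tert-butyldimethylsilyl)procyanidin B3 3,3''-bis-O-[3,4,5-tris(benzyloxy)benzoate] F2. Et3N·3HF in THF removes the eight aryl silyl ethers without touching esters or benzyl ethers and returns 7.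

**Step 1 (reduction and in situ condensation).** The yield is moderate, with 4→6 regioisomer and trimers as by-products, and borate can bind the catechols.

**Step 3 (hydrogenolysis).** The polyphenol may adsorb on the carbon support, debenzylation may stall, and the product may oxidise on work-up.
Fallback: it sets out from 4 and comes back at 8. Commercial methyl gallate is allylated (allyl bromide, K2CO3, acetone) to methyl 3,4,5-tris(allyloxy)benzoate F3 and saponified (LiOH, THF/H2O) to 3,4,5-tris(allyloxy)benzoic acid F4. The acid is activated with CDI to 1-[3,4,5-tris(allyloxy)benzoyl]imidazole F5 and transferred to 4 under the conditions of step 2 to give procyanidin B3 3,3''-bis-O-[3,4,5-tris(allyloxy)benzoate] F6. Pd(PPh3)4 (5 mol%) with morpholine in THF at rt removes the six allyl groups by π-allyl transfer and gives 8 without H2 or a carbon-supported catalyst.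

## Further compounds

F1 | step 2 | octa-O-(tert-butyldimethylsilyl)procyanidin B3 (eight phenols silylated, both C3–OH free) | O[C@H]1[C@H](c2c(O[Si](C)(C)C(C)(C)C)cc(O[Si](C)(C)C(C)(C)C)c3c2O[C@H](c2ccc(O[Si](C)(C)C(C)(C)C)c(O[Si](C)(C)C(C)(C)C)c2)[C@@H](O)C3)c2c(O[Si](C)(C)C(C)(C)C)cc(O[Si](C)(C)C(C)(C)C)cc2O[C@@H]1c1ccc(O[Si](C)(C)C(C)(C)C)c(O[Si](C)(C)C(C)(C)C)c1
F2 | step 2 | octa-O-(tert-butyldimethylsilyl)procyanidin B3 3,3''-bis-O-[3,4,5-tris(benzyloxy)benzoate] | O=C(O[C@H]1[C@H](c2c(O[Si](C)(C)C(C)(C)C)cc(O[Si](C)(C)C(C)(C)C)c3c2O[C@H](c2ccc(O[Si](C)(C)C(C)(C)C)c(O[Si](C)(C)C(C)(C)C)c2)[C@@H](OC(=O)c2cc(OCc4ccccc4)c(OCc4ccccc4)c(OCc4ccccc4)c2)C3)c2c(O[Si](C)(C)C(C)(C)C)cc(O[Si](C)(C)C(C)(C)C)cc2O[C@@H]1c1ccc(O[Si](C)(C)C(C)(C)C)c(O[Si](C)(C)C(C)(C)C)c1)c1cc(OCc2ccccc2)c(OCc2ccccc2)c(OCc2ccccc2)c1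
F3 | step 3 | methyl 3,4,5-tris(allyloxy)benzoate | COC(=O)c1cc(OCC=C)c(OCC=C)c(OCC=C)c1
F4 | step 3 | 3,4,5-tris(allyloxy)benzoic acid | OC(=O)c1cc(OCC=C)c(OCC=C)c(OCC=C)c1
F5 | step 3 | 1-[3,4,5-tris(allyloxy)benzoyl]imidazole | O=C(n1ccnc1)c1cc(OCC=C)c(OCC=C)c(OCC=C)c1
F6 | step 3 | procyanidin B3 3,3''-bis-O-[3,4,5-tris(allyloxy)benzoate] | O=C(O[C@H]1[C@H](c2c(O)cc(O)c3c2O[C@H](c2ccc(O)c(O)c2)[C@@H](OC(=O)c2cc(OCC=C)c(OCC=C)c(OCC=C)c2)C3)c2c(O)cc(O)cc2O[C@@H]1c1ccc(O)c(O)c1)c1cc(OCC=C)c(OCC=C)c(OCC=C)c1
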